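**Plan**
Labels: flavone 1 is benzo ring A, pyranone ring C and anisole ring B (C1' to C6'). Flavone 2 is benzo ring D, pyranone ring E and phenol ring F (double-primed atoms).
Enabling feature: ring B is 1,2,4-substituted (C2 of ring C on C1', C8'' on C2', OMe on C4'), and O1'' sits on C8a'' next to C8''. An ester from that oxygen to the carbon that becomes C2 therefore ties an aryl alkyne to a propiolate, and methoxyethyne supplies C4' and C5'.
Cuts, in retrosynthetic order: the four O-benzyl bonds; ring E at O1''-C2'', C3''-C4'' and C4''-C4a'' (alkyne, CO, aryl iodide); ring C at O1-C2 and C2-C3 (back to a biaryl lactone and an acetophenone); ring B at C1'-C2', C3'-C4' and C5'-C6'.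
Forward order: ring D is bought as phloroglucinaldehyde and its CHO is homologated to the C2'/C3' alkyne. Ring B and a bridging lactone then form together. An acetophenone dianion brings ring A and opens the lactone, and acid closes ring C. The one phenol set free is iodinated at C4a'', carbonylative annulation adds rings E and F, and hydrogenolysis finishes.
Stereochemistry: the target has no stereocentre and none is created; the C2'-C8'' axis is not controlled.

Key step: step 7

Remark: the SMILES carries no stereodescriptor, so the hindered C2'-C8'' axis is taken as unassigned and all open biaryls are handled as racemates.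

Step 1
Reactants: 1 2,4,6-trihydroxybenzaldehyde
Product: 2 2,4-bis(benzyloxy)-6-hydroxybenzaldehyde
Conditions: BnBr (2.05 equiv), K2CO3 (2.1 equiv), DMF, 0 °C to rt
Reagents that add atoms: benzyl bromide, BrCc1ccccc1
Why: Williamson etherification takes the acidic 4-OH and one ortho OH, while the last ortho OH is locked in a hydrogen bond to the formyl oxygen and reacts much more slowly, so two equivalents of halide stop at the dibenzyl ether.

Step 2
Reactants: 2 2,4-bis(benzyloxy)-6-hydroxybenzaldehyde
Product: 3 2,4-bis(benzyloxy)-6-(triisopropylsilyloxy)benzaldehyde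
Conditions: i-Pr3SiOTf (1.2 equiv), 2,6-lutidine (1.5 equiv), CH2Cl2, 0 °C
Reagents that add atoms: triisopropylsilyl trifluoromethanesulfonate, CC(C)[Si](OS(=O)(=O)C(F)(F)F)(C(C)C)C(C)C
Why: Silyl ether formation with a silyl triflate overrides the hydrogen bond, and masking this phenol keeps a phenoxide from deactivating the aldehyde in the basic homologation that follows.

Step 3
Reactants: 3 2,4-bis(benzyloxy)-6-(triisopropylsilyloxy)benzaldehyde
Product: 4 [3,5-bis(benzyloxy)-2-ethynylphenoxy]triisopropylsilane
Conditions: dimethyl (1-diazo-2-oxopropyl)phosphonate (1.5 equiv), K2CO3 (2 equiv), MeOH/THF, 0 °C to rt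
Reagents that add atoms: dimethyl (1-diazo-2-oxopropyl)phosphonate, CC(=O)C(=[N+]=[N-])P(=O)(OC)OC
Why: In this Seyferth-Gilbert homologation (Ohira-Bestmann variant), methanolysis frees the diazomethylphosphonate anion, which olefinates the aldehyde to a diazoalkene that loses N2 and rearranges by a 1,2-hydrogen shift to the terminal alkyne, a sequence that works on 2,4,6-trialkoxybenzaldehydes and spares benzyl and bulky silyl ethers.

Step 4
Reactants: 4 [3,5-bis(benzyloxy)-2-ethynylphenoxy]triisopropylsilane
Product: 5 3,5-bis(benzyloxy)-2-ethynylphenol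
Conditions: Bu4NF (1.1 equiv), AcOH (1.1 equiv), THF, 0 °C
Reagents that add atoms: none
Why: Fluoride cleaves the aryl silyl ether, and the acetic acid buffer protonates the phenoxide at once so that it does not add to its ortho alkyne.

Step 5
Reactants: 5 3,5-bis(benzyloxy)-2-ethynylphenol; 6 propiolic acid
Product: 7 3,5-bis(benzyloxy)-2-ethynylphenyl propiolate
Conditions: DCC (1.3 equiv), DMAP (5 mol%), CH2Cl2, -20 to 0 °C
Reagents that add atoms: none
Why: Steglich esterification is the standard way to aryl propiolates, and the low temperature and small DMAP charge suppress conjugate addition to the activated triple bond.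

Step 6
Reactants: 8 chloroacetaldehyde dimethyl acetal
Product: 10 methoxyethyne, via sodium methoxyethynide 9 (not isolated)
Conditions: NaNH2 (3.1 equiv), liquid NH3, -33 °C; NH3 evaporated; cold saturated aqueous NaCl, -20 °C; distilled into a -78 °C trap, kept as a ClCH2CH2Cl solution at -20 °C
Reagents that add atoms: none
Why: This is the classical double elimination route to alkoxyethynes, in which amide removes HCl and then MeOH from the chloroacetal, a third equivalent stores the alkyne as its sodium salt, and hydrolysis releases the low-boiling product for direct distillation.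

Step 7
Reactants: 7 3,5-bis(benzyloxy)-2-ethynylphenyl propiolate; 10 methoxyethyne
Product: 11 1,3-bis(benzyloxy)-9-methoxy-6H-benzo[c]chromen-6-one
Conditions: Cp*RuCl(cod) (10 mol%), 10 (5 equiv), ClCH2CH2Cl, sealed flask, 7 added by syringe pump over 4 h, 20 °C
Reagents that add atoms: none
Why: The Cp*RuCl fragment left after loss of cod binds both alkynes of 7 and couples them oxidatively to a ruthenacyclopentadiene, which forms C1'-C2'; 10 then coordinates and inserts into a Ru-C bond, and reductive elimination releases the arene and returns the catalyst. The closest known reaction type is the Cp*RuCl(cod)-catalysed (2+2+2) cycloaddition of ester-tethered 1,7-diynes with terminal monoalkynes, which gives benzo[c]chromen-6-ones. The six-membered lactone (C1', C2', C8'', C8a'', the ester oxygen and the carbonyl carbon) closes intramolecularly in the oxidative coupling, helped by the rigid o-phenylene backbone that holds the two alkynes four atoms apart, and ring B closes intermolecularly through the C3'-C4' and C5'-C6' bonds, so all six of its carbons come from alkynes. No stereocentre is created, and the C2'-C8'' bond is already present in 7 as an aryl-alkyne bond, so it is never forged between two crowded arenes. The step needs OMe at C4' and not at C5': in the metallacycle C6' lies beta to the ester carbonyl and is electron-poor while C3' is fed by the trioxygenated ring D, and in 10 the CH terminus is nucleophilic and the C-OMe carbon electrophilic, so the matched pairing C5'H-C6' and C4'(OMe)-C3' should give the para-alkoxy benzoate. The step also needs cross- over self-cycloaddition, which slow addition of 7 into an excess of 10 secures.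

Step 8
Reactants: 12 2',6'-dihydroxy-4'-methoxyacetophenone
Product: 13 1-[2-(benzyloxy)-6-hydroxy-4-methoxyphenyl]ethan-1-one
Conditions: BnBr (1.05 equiv), K2CO3 (1.2 equiv), acetone, reflux
Reagents that add atoms: benzyl bromide, BrCc1ccccc1
Why: Williamson etherification stops after one alkylation because the two phenols are equivalent at the outset and the survivor becomes firmly chelated to the ketone.

Step 9
Reactants: 11 1,3-bis(benzyloxy)-9-methoxy-6H-benzo[c]chromen-6-one; 13 1-[2-(benzyloxy)-6-hydroxy-4-methoxyphenyl]ethan-1-one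
Product: 15 1-[2-(benzyloxy)-6-hydroxy-4-methoxyphenyl]-3-[2',4'-bis(benzyloxy)-6'-hydroxy-5-methoxybiphenyl-2-yl]propane-1,3-dione, via dilithium dianion 14 (not isolated)
Conditions: 13 (1.2 equiv), LiN(SiMe3)2 (3.3 equiv per 13), THF, -78 to -10 °C; 11, -78 °C to rt; 1 M HCl, 0 °C
Reagents that add atoms: none
Why: This is a crossed Claisen acylation of an o-hydroxyacetophenone dianion by an aryl ester, the polyanion entry to flavone diketones, in which the carbon terminus of 14 adds to a lactone carbonyl that is activated as a phenol ester and twisted by the C1 benzyloxy group, the C8a'' phenoxide leaves, and the third equivalent of base stores the product as its diketonate so that ring opening cannot reverse.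

Step 10
Reactants: 15 1-[2-(benzyloxy)-6-hydroxy-4-methoxyphenyl]-3-[2',4'-bis(benzyloxy)-6'-hydroxy-5-methoxybiphenyl-2-yl]propane-1,3-dione
Product: 16 5-(benzyloxy)-2-[2',4'-bis(benzyloxy)-6'-hydroxy-5-methoxybiphenyl-2-yl]-7-methoxy-4H-chromen-4-one
Conditions: p-TsOH·H2O (20 mol%), toluene, 90 °C
Reagents that add atoms: none
Why: This acid-catalysed cyclodehydration of an o-hydroxyaryl 1,3-diketone is the closing step of Baker-Venkataraman-type flavone syntheses, in which the ring A phenol adds to the ring B ketone under equilibrating acid and loss of water gives the aromatic 4-pyranone as thermodynamic sink, whereas addition of the ring D phenol to the same carbon leads only to reversible ketals, and catalytic sulfonic acid leaves the benzyl ethers alone.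

Step 11
Reactants: 16 5-(benzyloxy)-2-[2',4'-bis(benzyloxy)-6'-hydroxy-5-methoxybiphenyl-2-yl]-7-methoxy-4H-chromen-4-one
Product: 17 5-(benzyloxy)-2-[2',4'-bis(benzyloxy)-6'-hydroxy-5'-iodo-5-methoxybiphenyl-2-yl]-7-methoxy-4H-chromen-4-one
Conditions: NIS (1.0 equiv), MeCN/CH2Cl2, -20 to 0 °C, dark
Reagents that add atoms: N-iodosuccinimide, O=C1CCC(=O)N1I
Why: Electrophilic aromatic iodination should pick ring D, the only ring with a free phenol and three donor oxygens but no acyl group, and within it C4a'' (between OH and one OBn) is more open than C6'' (between two OBn), the same site preference that gives 3-iodo-2-hydroxy-4,6-dialkoxyacetophenones.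

Step 12
Reactants: 17 5-(benzyloxy)-2-[2',4'-bis(benzyloxy)-6'-hydroxy-5'-iodo-5-methoxybiphenyl-2-yl]-7-methoxy-4H-chromen-4-one; 18 1-(benzyloxy)-4-ethynylbenzene
Product: 20 5,7-bis(benzyloxy)-8-{2-[5-(benzyloxy)-7-methoxy-4-oxo-4H-chromen-2-yl]-5-methoxyphenyl}-2-[4-(benzyloxy)phenyl]-4H-chromen-4-one, via aryl ynone 19 (not isolated)
Conditions: 18 (1.5 equiv), PdCl2(dppf) (5 mol%), CO (10 bar), Et2NH/DMF 1:2, 80 °C
Reagents that add atoms: carbon monoxide, [C-]#[O+]
Why: This is a carbonylative Sonogashira coupling with ring closure in one pot, the standard carbonylative annulation of o-iodophenols with terminal alkynes, in which zerovalent palladium inserts into the carbon-iodine bond at C4a'', CO gives the aroyl complex, alkynylation gives ynone 19, and reversible conjugate addition of Et2NH steers the neighbouring C8a'' phenol into 6-endo closure of ring E rather than 5-exo closure, while flavone 1 is safe because flavones are the end products of these very conditions.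

Step 13
Reactants: 20 5,7-bis(benzyloxy)-8-{2-[5-(benzyloxy)-7-methoxy-4-oxo-4H-chromen-2-yl]-5-methoxyphenyl}-2-[4-(benzyloxy)phenyl]-4H-chromen-4-one
Product: 21 5,7-dihydroxy-8-[2-(5-hydroxy-7-methoxy-4-oxo-4H-chromen-2-yl)-5-methoxyphenyl]-2-(4-hydroxyphenyl)-4H-chromen-4-one (CNP0329977.0)
Conditions: H2 (1 atm), Pd/C (10 wt%), THF/MeOH, rt
Reagents that add atoms: none
Why: Catalytic hydrogenolysis of the four aryl benzyl ethers is routine for benzylated flavones and, at one atmosphere and room temperature, should leave the two methyl ethers and the C2-C3 double bonds of both pyranones untouched.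

**Compound list**
1 | 2,4,6-trihydroxybenzaldehyde | O=Cc1c(O)cc(O)cc1O | starting material
2 | 2,4-bis(benzyloxy)-6-hydroxybenzaldehyde | O=Cc1c(O)cc(OCc2ccccc2)cc1OCc1ccccc1 | intermediate
3 | 2,4-bis(benzyloxy)-6-(triisopropylsilyloxy)benzaldehyde | O=Cc1c(O[Si](C(C)C)(C(C)C)C(C)C)cc(OCc2ccccc2)cc1OCc1ccccc1 | intermediate
4 | [3,5-bis(benzyloxy)-2-ethynylphenoxy]triisopropylsilane | C#Cc1c(O[Si](C(C)C)(C(C)C)C(C)C)cc(OCc2ccccc2)cc1OCc1ccccc1 | intermediate
5 | 3,5-bis(benzyloxy)-2-ethynylphenol | C#Cc1c(O)cc(OCc2ccccc2)cc1OCc1ccccc1 | intermediate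
6 | propiolic acid | C#CC(=O)O | starting material
7 | 3,5-bis(benzyloxy)-2-ethynylphenyl propiolate | C#CC(=O)Oc1cc(OCc2ccccc2)cc(OCc2ccccc2)c1C#C | intermediate
8 | chloroacetaldehyde dimethyl acetal | COC(CCl)OC | starting material
9 | sodium methoxyethynide | [Na+].[C-]#COC | intermediate
10 | methoxyethyne | COC#C | intermediate
11 | 1,3-bis(benzyloxy)-9-methoxy-6H-benzo[c]chromen-6-one | COc1ccc2c(c1)-c1c(OCc3ccccc3)cc(OCc3ccccc3)cc1OC2=O | intermediate
12 | 2',6'-dihydroxy-4'-methoxyacetophenone | CC(=O)c1c(O)cc(OC)cc1O | starting material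
13 | 1-[2-(benzyloxy)-6-hydroxy-4-methoxyphenyl]ethan-1-one | CC(=O)c1c(O)cc(OC)cc1OCc1ccccc1 | intermediate
14 | dilithium dianion (phenoxide enolate) of 13 | [Li+].[Li+].C=C([O-])c1c([O-])cc(OC)cc1OCc1ccccc1 | intermediate
15 | 1-[2-(benzyloxy)-6-hydroxy-4-methoxyphenyl]-3-[2',4'-bis(benzyloxy)-6'-hydroxy-5-methoxybiphenyl-2-yl]propane-1,3-dione | COc1ccc(C(=O)CC(=O)c2c(O)cc(OC)cc2OCc2ccccc2)c(-c2c(O)cc(OCc3ccccc3)cc2OCc2ccccc2)c1 | intermediate
16 | 5-(benzyloxy)-2-[2',4'-bis(benzyloxy)-6'-hydroxy-5-methoxybiphenyl-2-yl]-7-methoxy-4H-chromen-4-one | COc1ccc(-c2cc(=O)c3c(OCc4ccccc4)cc(OC)cc3o2)c(-c2c(O)cc(OCc3ccccc3)cc2OCc2ccccc2)c1 | intermediate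
17 | 5-(benzyloxy)-2-[2',4'-bis(benzyloxy)-6'-hydroxy-5'-iodo-5-methoxybiphenyl-2-yl]-7-methoxy-4H-chromen-4-one | COc1ccc(-c2cc(=O)c3c(OCc4ccccc4)cc(OC)cc3o2)c(-c2c(O)c(I)c(OCc3ccccc3)cc2OCc2ccccc2)c1 | intermediate
18 | 1-(benzyloxy)-4-ethynylbenzene | C#Cc1ccc(OCc2ccccc2)cc1 | starting material
19 | aryl ynone: 16 carrying a 3-[4-(benzyloxy)phenyl]prop-2-ynoyl group at C4a'' (biphenyl C5') | COc1ccc(-c2cc(=O)c3c(OCc4ccccc4)cc(OC)cc3o2)c(-c2c(O)c(C(=O)C#Cc3ccc(OCc4ccccc4)cc3)c(OCc3ccccc3)cc2OCc2ccccc2)c1 | intermediate
20 | 5,7-bis(benzyloxy)-8-{2-[5-(benzyloxy)-7-methoxy-4-oxo-4H-chromen-2-yl]-5-methoxyphenyl}-2-[4-(benzyloxy)phenyl]-4H-chromen-4-one | COc1ccc(-c2cc(=O)c3c(OCc4ccccc4)cc(OC)cc3o2)c(-c2c(OCc3ccccc3)cc(OCc3ccccc3)c3c(=O)cc(-c4ccc(OCc5ccccc5)cc4)oc23)c1 | intermediate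
21 | 5,7-dihydroxy-8-[2-(5-hydroxy-7-methoxy-4-oxo-4H-chromen-2-yl)-5-methoxyphenyl]-2-(4-hydroxyphenyl)-4H-chromen-4-one (CNP0329977.0) | COc1ccc(-c2cc(=O)c3c(O)cc(OC)cc3o2)c(-c2c(O)cc(O)c3c(=O)cc(-c4ccc(O)cc4)oc23)c1 | target

Total step count: 13. Longest linear sequence: 11 steps (steps 1, 2, 3, 4, 5, 7, 9, 10, 11, 12, 13).

**Steps most likely to fail**

Step 7. The ynol ether may insert in the reverse sense. The diyne may also cycloadd with itself, or the volatile, acid-sensitive alkyne may oligomerise at the metal before the metallacycle traps it.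
The fallback runs from 4 back to 11 and builds ring B by a polarity-controlled Diels-Alder benzannulation, which still avoids any arene-arene coupling. Alkyne 4 is deprotonated with n-BuLi in THF at -78 °C to its lithium acetylide F1. This is trapped with methyl chloroformate as methyl 3-[2,4-bis(benzyloxy)-6-(triisopropylsilyloxy)phenyl]prop-2-ynoate F2. Heating F2 with (E)-1-methoxy-3-(trimethylsilyloxy)buta-1,3-diene in xylene should give the cyclohexa-1,4-diene cycloadduct F3. The CH2 terminus of the diene bonds to the aryl-bearing beta carbon of the ynoate, so the ring oxygen must end up para to the ester. Dilute HCl aromatises F3 by loss of methanol and the silyl group to methyl 2',4'-bis(benzyloxy)-5-hydroxy-6'-(triisopropylsilyloxy)biphenyl-2-carboxylate F4. MeI and K2CO3 in acetone give the 5-methoxy ester F5. Bu4NF then frees the phenoxide, which closes onto the neighbouring ester to give 11.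

Step 10. The ring D phenol may capture the activated ring B carbonyl in competition with the ring A phenol, giving ketal or exocyclic enol ether formation. The resulting hemiketal may also fragment by retro-Claisen cleavage back to the lactone, or acid may trigger benzyl migration on ring D.
The fallback runs from 11 back to 16 and keeps the ring D oxygen masked until ring C exists. KOH in aqueous THF opens 11 to the dipotassium hydroxy-carboxylate F6. Allyl bromide in DMF converts this to allyl 6'-(allyloxy)-2',4'-bis(benzyloxy)-5-methoxybiphenyl-2-carboxylate F7. Dianion 14 is acylated by F7 to the O-allyl diketone F8, which has only one phenol and so only one mode of acid closure. p-TsOH in toluene gives the O-allyl flavone F9. Pd(PPh3)4 with morpholine in THF removes the allyl group to give 16, so the marked oxygen stays unique throughout.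

Step 12. Alkynylation may occur without CO uptake and be followed by closure to a benzofuran. Et2NH may intercept the aroylpalladium species, oxidative addition may be slow at the doubly flanked, electron-rich carbon-iodine bond, or the ynone may close 5-exo.
The fallback runs from 16 back to 19. It bypasses the iodide and installs the C4'' carbon by phenol-directed formylation. MgCl2, Et3N and paraformaldehyde in refluxing MeCN formylate exclusively ortho to the free phenol and give the C4a'' salicylaldehyde F10. The lithium acetylide F11, made from 18 and n-BuLi (2.2 equiv) in THF at -78 °C, adds to the aldehyde. This gives the propargylic alcohol F12 as a mixture of stereoisomers, whose carbinol centre is erased next. F12 is used without acid contact and oxidised with MnO2 in CH2Cl2 to ynone 19. Et2NH in EtOH at 40 °C closes 19 to 20.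

**Further compounds**
F1 | step 7 | lithium acetylide of 4 | [Li+].[C-]#Cc1c(O[Si](C(C)C)(C(C)C)C(C)C)cc(OCc2ccccc2)cc1OCc1ccccc1
F2 | step 7 | methyl 3-[2,4-bis(benzyloxy)-6-(triisopropylsilyloxy)phenyl]prop-2-ynoate | COC(=O)C#Cc1c(O[Si](C(C)C)(C(C)C)C(C)C)cc(OCc2ccccc2)cc1OCc1ccccc1
F3 | step 7 | methyl 2-[2,4-bis(benzyloxy)-6-(triisopropylsilyloxy)phenyl]-6-methoxy-4-(trimethylsilyloxy)cyclohexa-1,4-diene-1-carboxylate (racemic) | COC(=O)C1=C(c2c(O[Si](C(C)C)(C(C)C)C(C)C)cc(OCc3ccccc3)cc2OCc2ccccc2)CC(O[Si](C)(C)C)=CC1OC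
F4 | step 7 | methyl 2',4'-bis(benzyloxy)-5-hydroxy-6'-(triisopropylsilyloxy)biphenyl-2-carboxylate | COC(=O)c1ccc(O)cc1-c1c(O[Si](C(C)C)(C(C)C)C(C)C)cc(OCc2ccccc2)cc1OCc1ccccc1
F5 | step 7 | methyl 2',4'-bis(benzyloxy)-5-methoxy-6'-(triisopropylsilyloxy)biphenyl-2-carboxylate | COC(=O)c1ccc(OC)cc1-c1c(O[Si](C(C)C)(C(C)C)C(C)C)cc(OCc2ccccc2)cc1OCc1ccccc1
F6 | step 10 | dipotassium 2',4'-bis(benzyloxy)-5-methoxy-6'-oxidobiphenyl-2-carboxylate | [K+].[K+].COc1ccc(C(=O)[O-])c(-c2c([O-])cc(OCc3ccccc3)cc2OCc2ccccc2)c1
F7 | step 10 | allyl 6'-(allyloxy)-2',4'-bis(benzyloxy)-5-methoxybiphenyl-2-carboxylate | C=CCOC(=O)c1ccc(OC)cc1-c1c(OCC=C)cc(OCc2ccccc2)cc1OCc1ccccc1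
F8 | step 10 | 1-[6'-(allyloxy)-2',4'-bis(benzyloxy)-5-methoxybiphenyl-2-yl]-3-[2-(benzyloxy)-6-hydroxy-4-methoxyphenyl]propane-1,3-dione | COc1ccc(C(=O)CC(=O)c2c(O)cc(OC)cc2OCc2ccccc2)c(-c2c(OCC=C)cc(OCc3ccccc3)cc2OCc2ccccc2)c1
F9 | step 10 | 2-[6'-(allyloxy)-2',4'-bis(benzyloxy)-5-methoxybiphenyl-2-yl]-5-(benzyloxy)-7-methoxy-4H-chromen-4-one | COc1ccc(-c2cc(=O)c3c(OCc4ccccc4)cc(OC)cc3o2)c(-c2c(OCC=C)cc(OCc3ccccc3)cc2OCc2ccccc2)c1
F10 | step 12 | 4,6-bis(benzyloxy)-3-{2-[5-(benzyloxy)-7-methoxy-4-oxo-4H-chromen-2-yl]-5-methoxyphenyl}-2-hydroxybenzaldehyde | COc1ccc(-c2cc(=O)c3c(OCc4ccccc4)cc(OC)cc3o2)c(-c2c(O)c(C=O)c(OCc3ccccc3)cc2OCc2ccccc2)c1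
F11 | step 12 | lithium acetylide of 18 | [Li+].[C-]#Cc1ccc(OCc2ccccc2)cc1
F12 | step 12 | propargylic alcohol: 16 carrying a 3-[4-(benzyloxy)phenyl]-1-hydroxyprop-2-ynyl group at C4a'' (mixture of stereoisomers) | COc1ccc(-c2cc(=O)c3c(OCc4ccccc4)cc(OC)cc3o2)c(-c2c(O)c(C(O)C#Cc3ccc(OCc4ccccc4)cc3)c(OCc3ccccc3)cc2OCc2ccccc2)c1
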